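**Retrosynthetic overview**

1. The last step is hydrogenolysis of six benzyl ethers; before it, both stereocentres (flavan C2 and C3) are set together by an asymmetric transfer hydrogenation with dynamic kinetic resolution of a racemic flavan-3-one.
2. The flavan-3-one is the hydrolysed form of a 3-methoxy-2H-chromene, whose pyran ring is cut at C4–C4a and at O1–C2 in one formal [3+3] annulation of a para-flavonyl phenol with (Z)-2-methoxy-3-(4-benzyloxyphenyl)propenal (ortho-hydroxyalkylation, vinyl ortho-quinone methide, oxa-6π electrocyclization).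
3. Enabling feature: flavan ring A is a phloroglucinol ring in which C4a is an electron-rich CH ortho to the phenolic O1 on C8a, and the flavonyl group at C6 is para to O1, so C4a and C8 of the phenol are equivalent and only one annulation product can form once O5 and O7 are benzylated. C3 carries oxygen, so C4–C3–C2 maps onto an α-oxygenated cinnamaldehyde.
4. The phenol comes from Negishi coupling of 3-iodo-tri-O-benzylapigenin with a 2,6-bis(benzyloxy)-4-silyloxyphenylzinc reagent; the enal comes from 4-(benzyloxy)benzaldehyde by Horner–Wadsworth–Emmons olefination, reduction and oxidation.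
5. Ring order: the chromone rings (bought with apigenin) and all benzene rings are ready-made; the only ring built is the flavan pyran ring, closed in the key step.

Key step: step 10

Assumption: the biaryl axis between flavone C3 and flavan C6 has no descriptor in the given structure, so it is treated as not stereogenic; intermediates and product may appear as rotamers about it, and only C2 and C3 are controlled.

**Step 1**
Reactants: 1 apigenin
Product: 2 5,7-bis(benzyloxy)-2-[4-(benzyloxy)phenyl]-4H-chromen-4-one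
Conditions: BnBr (4 equiv), K2CO3, DMF, 80 °C
Reagents that add atoms: benzyl bromide, BrCc1ccccc1
Why: Williamson etherification of all three phenols, in which the hydrogen-bonded 5-OH reacts last and is driven by excess benzyl bromide and heat; no stereocentre is involved.

**Step 2**
Reactants: 2 5,7-bis(benzyloxy)-2-[4-(benzyloxy)phenyl]-4H-chromen-4-one
Product: 4 5,7-bis(benzyloxy)-2-[4-(benzyloxy)phenyl]-3-iodo-4H-chromen-4-one, via 3-lithiochromone 3 (not isolated)
Conditions: LiN(iPr)2, THF, −78 °C; then I2, −78 °C to rt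
Reagents that add atoms: iodine, II
Why: The vinylic C3–H next to the carbonyl is the most acidic C–H of the chromone, so low-temperature lithiation and iodinolysis should put iodine at C3 only, whereas electrophilic iodination would compete at C6 and C8.

**Step 3**
Reactants: 5 3,5-bis(benzyloxy)phenol
Product: 6 [3,5-bis(benzyloxy)phenoxy]tri(propan-2-yl)silane
Conditions: iPr3SiCl, imidazole, DMF, rt
Reagents that add atoms: chlorotri(propan-2-yl)silane, CC(C)[Si](Cl)(C(C)C)C(C)C
Why: Standard silylation of a phenol; the bulky silyl ether masks the oxygen that later becomes O1 and shields its two ortho positions in the next step.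

**Step 4**
Reactants: 6 [3,5-bis(benzyloxy)phenoxy]tri(propan-2-yl)silane
Product: 7 [3,5-bis(benzyloxy)-4-bromophenoxy]tri(propan-2-yl)silane
Conditions: NBS, CH2Cl2, −40 to 0 °C
Reagents that add atoms: N-bromosuccinimide, O=C1CCC(=O)N1Br
Why: Electrophilic aromatic bromination should go to the carbon ortho to both benzyloxy groups and para to the silyloxy group, which is the most activated position and the one not shielded by the triisopropylsilyl group.

**Step 5**
Reactants: 7 [3,5-bis(benzyloxy)-4-bromophenoxy]tri(propan-2-yl)silane; 4 5,7-bis(benzyloxy)-2-[4-(benzyloxy)phenyl]-3-iodo-4H-chromen-4-one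
Product: 10 5,7-bis(benzyloxy)-2-[4-(benzyloxy)phenyl]-3-[2,6-bis(benzyloxy)-4-(triisopropylsilyloxy)phenyl]-4H-chromen-4-one, via aryllithium 8 (not isolated), via arylzinc chloride 9 (not isolated)
Conditions: n-BuLi, THF, −78 °C; ZnCl2, −78 °C to rt; then 4, Pd2(dba)3 (cat.), RuPhos (cat.), THF, 65 °C
Reagents that add atoms: none
Why: Bromine–lithium exchange at −78 °C outruns benzylic deprotonation, the arylzinc leaves the chromone carbonyl alone, and Negishi coupling with a bulky dialkylbiarylphosphine ligand is an established way to tetra-ortho-substituted biaryls.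

**Step 6**
Reactants: 10 5,7-bis(benzyloxy)-2-[4-(benzyloxy)phenyl]-3-[2,6-bis(benzyloxy)-4-(triisopropylsilyloxy)phenyl]-4H-chromen-4-one
Product: 11 5,7-bis(benzyloxy)-2-[4-(benzyloxy)phenyl]-3-[2,6-bis(benzyloxy)-4-hydroxyphenyl]-4H-chromen-4-one
Conditions: Bu4NF, AcOH, THF, 0 °C
Reagents that add atoms: none
Why: Fluoride cleaves the aryl silyl ether selectively, acetic acid buffers the phenoxide, and benzyl ethers and the chromone are inert.

**Step 7**
Reactants: 12 4-(benzyloxy)benzaldehyde; 13 methyl 2-(dimethoxyphosphoryl)-2-methoxyacetate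
Product: 15 methyl (Z)-3-[4-(benzyloxy)phenyl]-2-methoxyprop-2-enoate, via sodium phosphonate carbanion 14 (not isolated)
Conditions: NaH, THF, 0 °C; then 12, 0 °C to rt
Reagents that add atoms: none
Why: Horner–Wadsworth–Emmons olefination, which with an α-methoxy phosphonate should give mainly the (Z)-ester (aryl trans to the ester); the alkene geometry is in any case erased in step 10.

**Step 8**
Reactants: 15 methyl (Z)-3-[4-(benzyloxy)phenyl]-2-methoxyprop-2-enoate
Product: 16 (Z)-3-[4-(benzyloxy)phenyl]-2-methoxyprop-2-en-1-ol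
Conditions: iBu2AlH, CH2Cl2, −78 to 0 °C; aq. potassium sodium tartrate
Reagents that add atoms: none
Why: 1,2-Reduction of the conjugated ester to the allylic alcohol by the aluminium hydride at low temperature, with the enol ether and the benzyl ether untouched.

**Step 9**
Reactants: 16 (Z)-3-[4-(benzyloxy)phenyl]-2-methoxyprop-2-en-1-ol
Product: 17 (Z)-3-[4-(benzyloxy)phenyl]-2-methoxyprop-2-enal
Conditions: MnO2, CH2Cl2, rt
Reagents that add atoms: none
Why: MnO2 oxidizes allylic alcohols selectively to enals without over-oxidation.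

**Step 10**
Reactants: 11 5,7-bis(benzyloxy)-2-[4-(benzyloxy)phenyl]-3-[2,6-bis(benzyloxy)-4-hydroxyphenyl]-4H-chromen-4-one; 17 (Z)-3-[4-(benzyloxy)phenyl]-2-methoxyprop-2-enal
Product: 20 3-{5,7-bis(benzyloxy)-2-[4-(benzyloxy)phenyl]-3-methoxy-2H-chromen-6-yl}-5,7-bis(benzyloxy)-2-[4-(benzyloxy)phenyl]-4H-chromen-4-one (racemic at C2), via benzodioxaborin 18 (not isolated), via vinyl ortho-quinone methide 19 (not isolated)
Conditions: PhB(OH)2 (1.2 equiv), EtCO2H (cat.), toluene, reflux, Dean–Stark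
Reagents that add atoms: none
Why: PhB(OH)2 ties the phenolic oxygen of 11 and the aldehyde of 17 together, so the ortho carbon (future C4a) adds to the aldehyde carbon (C4) to give dioxaborin 18, which loses the boron template on heating to give the vinyl ortho-quinone methide 19; thermal disrotatory oxa-6π electrocyclization of this 1-oxatriene then forms O1–C2 and restores the aromatic ring. The closest known reaction type is the phenylboronic acid-templated chromenylation of phenols with α,β-unsaturated aldehydes, cinnamaldehydes included, which gives 2-aryl-2H-chromenes. One ring is closed, the pyran ring, by 6π electrocyclization after the intermolecular ortho-selective C4–C4a bond formation. The new stereocentre C2 is formed without control (racemic) on purpose, because it becomes epimerizable in ketone 21 and is set in step 12. The step needs ortho regioselectivity and a single ring-closing oxygen: 11 has one free OH, its two ortho CH positions are equivalent and the other two oxygens of that ring are benzylated, so the flavonyl group must end at C6 between C5–OBn and C7–OBn, and the chromone carbonyl, a vinylogous ester, does not compete with the aldehyde. The α-methoxy group rides through as the C3 enol ether, so the product already holds C3 at the ketone oxidation level.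

**Step 11**
Reactants: 20 3-{5,7-bis(benzyloxy)-2-[4-(benzyloxy)phenyl]-3-methoxy-2H-chromen-6-yl}-5,7-bis(benzyloxy)-2-[4-(benzyloxy)phenyl]-4H-chromen-4-one
Product: 21 5,7-bis(benzyloxy)-2-[4-(benzyloxy)phenyl]-6-{5,7-bis(benzyloxy)-2-[4-(benzyloxy)phenyl]-4-oxo-4H-chromen-3-yl}chroman-3-one (racemic at C2)
Conditions: 1 M aq. HCl, THF, rt, argon
Reagents that add atoms: water, O
Why: Acid-catalysed enol ether hydrolysis (protonation at C4, addition of water to the C3 oxocarbenium ion, loss of methanol) unmasks the C3 ketone, while C2 stays racemic as wanted for the next step.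

**Step 12**
Reactants: 21 5,7-bis(benzyloxy)-2-[4-(benzyloxy)phenyl]-6-{5,7-bis(benzyloxy)-2-[4-(benzyloxy)phenyl]-4-oxo-4H-chromen-3-yl}chroman-3-one
Product: 22 (2R,3R)-5,7-bis(benzyloxy)-2-[4-(benzyloxy)phenyl]-6-{5,7-bis(benzyloxy)-2-[4-(benzyloxy)phenyl]-4-oxo-4H-chromen-3-yl}chroman-3-ol
Conditions: RuCl(p-cymene)[(R,R)-TsDPEN] (cat.), HCO2H/Et3N (5:2), DMF, 40 °C
Reagents that add atoms: none
Why: Noyori-type asymmetric transfer hydrogenation with dynamic kinetic resolution, in which C2–H (α to the ketone, benzylic and α to the aryloxy oxygen) lets the C2 epimers interconvert through the enol while the chiral Ru–H reduces one of them faster; hydride should add to C3 anti to the C2 aryl group to give the 2,3-cis alcohol, and the (R,R) ligand is assigned by the CH/π model (C2-aryl side of the ketone under the p-cymene) to attack the Si face of C3 and so give (2R,3R), the closest precedent being the reduction of 2-arylcyclohexanones and 3-arylchroman-4-ones to cis alcohols.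

**Step 13**
Reactants: 22 (2R,3R)-5,7-bis(benzyloxy)-2-[4-(benzyloxy)phenyl]-6-{5,7-bis(benzyloxy)-2-[4-(benzyloxy)phenyl]-4-oxo-4H-chromen-3-yl}chroman-3-ol
Product: 23 (2R,3R)-6-[5,7-dihydroxy-2-(4-hydroxyphenyl)-4-oxo-4H-chromen-3-yl]-2-(4-hydroxyphenyl)chromane-3,5,7-triol
Conditions: H2 (1 atm), Pd(OH)2/C, THF/MeOH, rt
Reagents that add atoms: none
Why: Hydrogenolysis of the six benzyl ethers under conditions standard for benzylated flavan-3-ols, which should leave the cyclic benzylic C2–O1 ether, the tetrasubstituted chromone double bond and both stereocentres untouched.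

**Compound list**

1 | apigenin | O=c1cc(-c2ccc(O)cc2)oc2cc(O)cc(O)c12 | starting material
2 | 5,7-bis(benzyloxy)-2-[4-(benzyloxy)phenyl]-4H-chromen-4-one | O=c1cc(-c2ccc(OCc3ccccc3)cc2)oc2cc(OCc3ccccc3)cc(OCc3ccccc3)c12 | intermediate
3 | 3-lithio derivative of 2 (not isolated) | O=c1c([Li])c(-c2ccc(OCc3ccccc3)cc2)oc2cc(OCc3ccccc3)cc(OCc3ccccc3)c12 | intermediate
4 | 5,7-bis(benzyloxy)-2-[4-(benzyloxy)phenyl]-3-iodo-4H-chromen-4-one | O=c1c(I)c(-c2ccc(OCc3ccccc3)cc2)oc2cc(OCc3ccccc3)cc(OCc3ccccc3)c12 | intermediate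
5 | 3,5-bis(benzyloxy)phenol | Oc1cc(OCc2ccccc2)cc(OCc2ccccc2)c1 | starting material
6 | [3,5-bis(benzyloxy)phenoxy]tri(propan-2-yl)silane | CC(C)[Si](Oc1cc(OCc2ccccc2)cc(OCc2ccccc2)c1)(C(C)C)C(C)C | intermediate
7 | [3,5-bis(benzyloxy)-4-bromophenoxy]tri(propan-2-yl)silane | CC(C)[Si](Oc1cc(OCc2ccccc2)c(Br)c(OCc2ccccc2)c1)(C(C)C)C(C)C | intermediate
8 | [2,6-bis(benzyloxy)-4-(triisopropylsilyloxy)phenyl]lithium (not isolated) | CC(C)[Si](Oc1cc(OCc2ccccc2)c([Li])c(OCc2ccccc2)c1)(C(C)C)C(C)C | intermediate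
9 | [2,6-bis(benzyloxy)-4-(triisopropylsilyloxy)phenyl]zinc chloride (not isolated) | CC(C)[Si](Oc1cc(OCc2ccccc2)c([Zn]Cl)c(OCc2ccccc2)c1)(C(C)C)C(C)C | intermediate
10 | 5,7-bis(benzyloxy)-2-[4-(benzyloxy)phenyl]-3-[2,6-bis(benzyloxy)-4-(triisopropylsilyloxy)phenyl]-4H-chromen-4-one | O=c1c(-c2c(OCc3ccccc3)cc(O[Si](C(C)C)(C(C)C)C(C)C)cc2OCc2ccccc2)c(-c2ccc(OCc3ccccc3)cc2)oc2cc(OCc3ccccc3)cc(OCc3ccccc3)c12 | intermediate
11 | 5,7-bis(benzyloxy)-2-[4-(benzyloxy)phenyl]-3-[2,6-bis(benzyloxy)-4-hydroxyphenyl]-4H-chromen-4-one | O=c1c(-c2c(OCc3ccccc3)cc(O)cc2OCc2ccccc2)c(-c2ccc(OCc3ccccc3)cc2)oc2cc(OCc3ccccc3)cc(OCc3ccccc3)c12 | intermediate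
12 | 4-(benzyloxy)benzaldehyde | O=Cc1ccc(OCc2ccccc2)cc1 | starting material
13 | methyl 2-(dimethoxyphosphoryl)-2-methoxyacetate | COC(C(=O)OC)P(=O)(OC)OC | starting material
14 | sodium salt of the carbanion of 13 (not isolated) | [Na+].COC(=C([O-])OC)P(=O)(OC)OC | intermediate
15 | methyl (Z)-3-[4-(benzyloxy)phenyl]-2-methoxyprop-2-enoate | CO/C(C(=O)OC)=C\c1ccc(OCc2ccccc2)cc1 | intermediate
16 | (Z)-3-[4-(benzyloxy)phenyl]-2-methoxyprop-2-en-1-ol | CO/C(CO)=C\c1ccc(OCc2ccccc2)cc1 | intermediate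
17 | (Z)-3-[4-(benzyloxy)phenyl]-2-methoxyprop-2-enal | CO/C(C=O)=C\c1ccc(OCc2ccccc2)cc1 | intermediate
18 | 2-phenyl-4H-1,3,2-benzodioxaborin from 11, 17 and PhB(OH)2, carrying the (Z)-2-(4-benzyloxyphenyl)-1-methoxyvinyl group at C4 (not isolated, racemic) | CO/C(=C\c1ccc(OCc2ccccc2)cc1)C1OB(c2ccccc2)Oc2cc(OCc3ccccc3)c(-c3c(-c4ccc(OCc5ccccc5)cc4)oc4cc(OCc5ccccc5)cc(OCc5ccccc5)c4c3=O)c(OCc3ccccc3)c21 | intermediate
19 | vinyl ortho-quinone methide (1-oxatriene; alkene geometry not defined; not isolated) | O=C1C=C(OCc2ccccc2)C(c2c(-c3ccc(OCc4ccccc4)cc3)oc3cc(OCc4ccccc4)cc(OCc4ccccc4)c3c2=O)=C(OCc2ccccc2)C1=CC(OC)=Cc1ccc(OCc2ccccc2)cc1 | intermediate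
20 | 3-{5,7-bis(benzyloxy)-2-[4-(benzyloxy)phenyl]-3-methoxy-2H-chromen-6-yl}-5,7-bis(benzyloxy)-2-[4-(benzyloxy)phenyl]-4H-chromen-4-one (racemic at C2) | COC1=Cc2c(OCc3ccccc3)c(-c3c(-c4ccc(OCc5ccccc5)cc4)oc4cc(OCc5ccccc5)cc(OCc5ccccc5)c4c3=O)c(OCc3ccccc3)cc2OC1c1ccc(OCc2ccccc2)cc1 | intermediate
21 | 5,7-bis(benzyloxy)-2-[4-(benzyloxy)phenyl]-6-{5,7-bis(benzyloxy)-2-[4-(benzyloxy)phenyl]-4-oxo-4H-chromen-3-yl}chroman-3-one (racemic at C2) | O=C1Cc2c(OCc3ccccc3)c(-c3c(-c4ccc(OCc5ccccc5)cc4)oc4cc(OCc5ccccc5)cc(OCc5ccccc5)c4c3=O)c(OCc3ccccc3)cc2OC1c1ccc(OCc2ccccc2)cc1 | intermediate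
22 | (2R,3R)-5,7-bis(benzyloxy)-2-[4-(benzyloxy)phenyl]-6-{5,7-bis(benzyloxy)-2-[4-(benzyloxy)phenyl]-4-oxo-4H-chromen-3-yl}chroman-3-ol | O=c1c(-c2c(OCc3ccccc3)cc3c(c2OCc2ccccc2)C[C@@H](O)[C@@H](c2ccc(OCc4ccccc4)cc2)O3)c(-c2ccc(OCc3ccccc3)cc2)oc2cc(OCc3ccccc3)cc(OCc3ccccc3)c12 | intermediate
23 | (2R,3R)-6-[5,7-dihydroxy-2-(4-hydroxyphenyl)-4-oxo-4H-chromen-3-yl]-2-(4-hydroxyphenyl)chromane-3,5,7-triol | O=c1c(-c2c(O)cc3c(c2O)C[C@@H](O)[C@@H](c2ccc(O)cc2)O3)c(-c2ccc(O)cc2)oc2cc(O)cc(O)c12 | target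

**Step count and risks**

Total step count: 13. Longest linear sequence: 8 steps (steps 3, 4, 5, 6, 10, 11, 12, 13 from 5; the same length from 1 through steps 1, 2, 5, 6, 10, 11, 12, 13).

Steps most likely to fail:

Step 12. Epimerization at C2 may be slower than reduction, so the process would stall as a plain kinetic resolution. Facial selectivity at C3 may also be poor or of the opposite sense to the model, in which case the (S,S) ligand is tried first, and the chromone may be partly reduced on long exposure. Fallback (sets out from 21, returns at 22): reduction of 21 with LiBH(s-Bu)3 in THF at −78 °C, the established substrate-controlled route to 2,3-cis-flavan-3-ols, should give the cis alcohol as a racemate, that is 22 together with its (2S,3S) enantiomer F1. Esterification of this mixture with (S)-2-methoxy-2-phenylacetic acid (DCC, DMAP, CH2Cl2) should give the (2R,3R) O-methylmandelate F2 and the (2S,3S) O-methylmandelate F3, which are diastereomers and should separate by chromatography or crystallization. Methanolysis of F2 (K2CO3, MeOH/THF, rt) returns 22.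

Step 10. Ortho-hydroxyalkylation may be sluggish with the α-substituted enal, the enol ether may hydrolyse early under the acidic conditions, and the ortho-quinone methide may oligomerize faster than it electrocyclizes. Fallback (sets out from 11 and 12, returns at 21): addition of CH2=CHMgBr to 12 gives the allylic alcohol 1-[4-(benzyloxy)phenyl]prop-2-en-1-ol F4. Acid-catalysed Friedel–Crafts allylation of 11 with F4 (H2SO4 on SiO2, CH2Cl2) should give, through the cinnamyl cation, the ortho-(E)-cinnamyl phenol F5. Epoxidation with mCPBA (NaHCO3, CH2Cl2, 0 °C) gives the trans epoxide F6, which the neighbouring phenol opens at the benzylic carbon (6-endo, inversion, completed by a trace of camphorsulfonic acid) to give the racemic 2,3-trans-flavan-3-ol F7. Dess–Martin oxidation of F7 returns ketone 21, so the ring is built by separate C–C and C–O bond formations and the C3 oxygen comes from the epoxide.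

Step 5. Transmetalation and reductive elimination may be slow in forming the tetra-ortho-substituted biaryl, with protodemetalation of the arylzinc and reduction of iodide 4 taking over. Fallback (sets out from 7, returns at 10): Pd-catalysed α-arylation of commercial 1-[2,4-bis(benzyloxy)-6-hydroxyphenyl]ethanone with 7 (Pd2(dba)3, XPhos, excess NaOtBu, toluene, 80 °C) gives the deoxybenzoin F8. Treatment with 4-(benzyloxy)benzoyl chloride and DBU in pyridine at 80 °C gives the aryl ester F9, Baker–Venkataraman acyl shift to the 1,3-diketone F10 and cyclodehydration in the same flask. This returns 10 with the chromone ring built around the hindered aryl–C3 bond instead of coupled to it.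

**Further compounds**

F1 | step 12 | (2S,3S) enantiomer of 22 | O=c1c(-c2c(OCc3ccccc3)cc3c(c2OCc2ccccc2)C[C@H](O)[C@H](c2ccc(OCc4ccccc4)cc2)O3)c(-c2ccc(OCc3ccccc3)cc2)oc2cc(OCc3ccccc3)cc(OCc3ccccc3)c12
F2 | step 12 | (2R,3R) O-methylmandelate: ester of 22 with (S)-2-methoxy-2-phenylacetic acid | O=c1c(-c2c(OCc3ccccc3)cc3c(c2OCc2ccccc2)C[C@@H](OC(=O)[C@@H](OC)c2ccccc2)[C@@H](c2ccc(OCc4ccccc4)cc2)O3)c(-c2ccc(OCc3ccccc3)cc2)oc2cc(OCc3ccccc3)cc(OCc3ccccc3)c12
F3 | step 12 | (2S,3S) O-methylmandelate: ester of F1 with (S)-2-methoxy-2-phenylacetic acid | O=c1c(-c2c(OCc3ccccc3)cc3c(c2OCc2ccccc2)C[C@H](OC(=O)[C@@H](OC)c2ccccc2)[C@H](c2ccc(OCc4ccccc4)cc2)O3)c(-c2ccc(OCc3ccccc3)cc2)oc2cc(OCc3ccccc3)cc(OCc3ccccc3)c12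
F4 | step 10 | 1-[4-(benzyloxy)phenyl]prop-2-en-1-ol (racemic) | C=CC(O)c1ccc(OCc2ccccc2)cc1
F5 | step 10 | 5,7-bis(benzyloxy)-2-[4-(benzyloxy)phenyl]-3-{2,6-bis(benzyloxy)-3-[(E)-3-(4-benzyloxyphenyl)prop-2-enyl]-4-hydroxyphenyl}-4H-chromen-4-one | O=c1c(-c2c(OCc3ccccc3)c(C/C=C/c3ccc(OCc4ccccc4)cc3)c(O)cc2OCc2ccccc2)c(-c2ccc(OCc3ccccc3)cc2)oc2cc(OCc3ccccc3)cc(OCc3ccccc3)c12
F6 | step 10 | trans epoxide of F5 (racemic, one enantiomer drawn) | O=c1c(-c2c(OCc3ccccc3)c(C[C@@H]3O[C@H]3c3ccc(OCc4ccccc4)cc3)c(O)cc2OCc2ccccc2)c(-c2ccc(OCc3ccccc3)cc2)oc2cc(OCc3ccccc3)cc(OCc3ccccc3)c12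
F7 | step 10 | 2,3-trans diastereomer of 22 (racemic, (2R,3S) enantiomer drawn) | O=c1c(-c2c(OCc3ccccc3)cc3c(c2OCc2ccccc2)C[C@H](O)[C@@H](c2ccc(OCc4ccccc4)cc2)O3)c(-c2ccc(OCc3ccccc3)cc2)oc2cc(OCc3ccccc3)cc(OCc3ccccc3)c12
F8 | step 5 | 1-[2,4-bis(benzyloxy)-6-hydroxyphenyl]-2-[2,6-bis(benzyloxy)-4-(triisopropylsilyloxy)phenyl]ethanone | O=C(Cc1c(OCc2ccccc2)cc(O[Si](C(C)C)(C(C)C)C(C)C)cc1OCc1ccccc1)c1c(O)cc(OCc2ccccc2)cc1OCc1ccccc1
F9 | step 5 | 4-(benzyloxy)benzoate ester of the phenol of F8 | O=C(Cc1c(OCc2ccccc2)cc(O[Si](C(C)C)(C(C)C)C(C)C)cc1OCc1ccccc1)c1c(OC(=O)c2ccc(OCc3ccccc3)cc2)cc(OCc2ccccc2)cc1OCc1ccccc1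
F10 | step 5 | 1-[2,4-bis(benzyloxy)-6-hydroxyphenyl]-3-[4-(benzyloxy)phenyl]-2-[2,6-bis(benzyloxy)-4-(triisopropylsilyloxy)phenyl]propane-1,3-dione (racemic) | O=C(c1ccc(OCc2ccccc2)cc1)C(c1c(OCc2ccccc2)cc(O[Si](C(C)C)(C(C)C)C(C)C)cc1OCc1ccccc1)C(=O)c1c(O)cc(OCc2ccccc2)cc1OCc1ccccc1
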